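## Retrosynthetic overview

- The target, 3,5-dibromo-4-chloro-2-(2,4-dibromophenoxy)phenol, is traced back through mesylate cleavage, Sandmeyer chlorination, amine-directed dibromination and nitro reduction to 2-(2,4-dibromophenoxy)-4-nitrophenol.
- Key disconnection: the C3–C4 and C4–C5 bonds of ring A are cut, so the nitrophenol comes from 3-(2,4-dibromophenoxy)-4H-pyran-4-one and nitromethane, whose carbon becomes C4.
- The pyranone comes from 2,4-dibromophenol by O-alkylation with chloroacetone, aminomethylenation with DMF dimethyl acetal, Claisen formylation with ethyl formate and acid closure.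
- Ring order: ring B is bought intact, the 4-pyranone ring is closed third, and carbocyclic ring A is made from it in the fourth step.
- Structural feature: in ring A, C4 (the Cl carbon) lies para to C1–OH and between the brominated C3 and C5, the same relationship the ring oxygen of a 4-pyranone has to its carbonyl. Replacing that oxygen by C–NO2 gives ring A with nitrogen at C4, which directs both bromines and is then exchanged for chlorine.

Key step: step 4

Remark on the chemistry: the double-bond geometries written for the enaminone 5 and for the unisolated open-chain intermediates 7 and 10 are the expected ones; they are lost on ring closure and have no consequence for the route.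

## Route

Step 1
Reactants: 1 2,4-dibromophenol; 2 chloroacetone
Product: 3 1-(2,4-dibromophenoxy)propan-2-one
Conditions: K2CO3 (1.5 equiv), KI (0.1 equiv), acetone, reflux
Reagents that add atoms: none
Why: Williamson ether synthesis, in which the phenoxide displaces chloride from the activated alpha-halo ketone by SN2 with iodide catalysis, so the aryl ether oxygen is attached at an sp3 carbon without any aryl coupling.

Step 2
Reactants: 3 1-(2,4-dibromophenoxy)propan-2-one; 4 N,N-dimethylformamide dimethyl acetal
Product: 5 (Z)-3-(2,4-dibromophenoxy)-4-(dimethylamino)but-3-en-2-one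
Conditions: DMF dimethyl acetal (1.5 equiv), toluene, 100 °C, methanol distilled off
Reagents that add atoms: none
Why: Amide acetal condensation (enaminone formation) should occur at the more acidic aryloxy-substituted methylene with loss of two methanol, and the site of this first one-carbon unit is not critical because the pyranone needs one carbon on each side of the ketone.

Step 3
Reactants: 5 (Z)-3-(2,4-dibromophenoxy)-4-(dimethylamino)but-3-en-2-one; 6 ethyl formate
Product: 8 3-(2,4-dibromophenoxy)-4H-pyran-4-one, via hydroxymethylene enaminone 7 (not isolated)
Conditions: HCO2Et (3 equiv), KOtBu (1.5 equiv), THF, 0 °C to rt; then 2 M HCl, rt to 50 °C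
Reagents that add atoms: none
Why: Crossed Claisen formylation at the methyl group, the only enolizable position left, gives the potassium enolate of 7, and on acidification the enol oxygen should add to the enaminone beta carbon and expel dimethylamine (6-endo-trig addition-elimination) to give the 4-pyranone.

Step 4
Reactants: 8 3-(2,4-dibromophenoxy)-4H-pyran-4-one; 9 nitromethane
Product: 11 2-(2,4-dibromophenoxy)-4-nitrophenol, via open-chain nitro dienone 10 (not isolated)
Conditions: MeNO2 (5 equiv), KOtBu (2.5 equiv), tBuOH, rt to 80 °C; then 1 M HCl
Reagents that add atoms: none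
Why: The nitronate of 9 should add in conjugate fashion to the unsubstituted C6 (or C2) of pyranone 8, and E1cB expulsion of the ring oxygen (retro-oxa-Michael) then opens the heterocycle to the enolate of the formyl ketone 10. The nitromethyl carbon of 10 is still acidic; its anion is delocalized through the C2=C3 bond of the chain, which lets that bond reach the Z geometry, and it attacks the unmasked formyl carbon in a 6-exo-trig intramolecular Henry (nitro-aldol) reaction that closes ring A and forms its C3–C4 and C4–C5 bonds. Loss of water and tautomerization should deliver the 4-nitrophenolate, whose aromaticity and low basicity make the sequence irreversible. The closest known reaction type is the alkoxide-mediated conversion of 2,6-disubstituted 4-pyranones with nitromethane into 3,5-disubstituted 4-nitrophenols, a relative of the pyrylium to nitrobenzene ring transformation. No stereocenter is formed. The step needs attack at an alpha carbon and not at the carbonyl carbon, which the vinylogous-ester character of C4 and the two unhindered, hydrogen-bearing alpha carbons should secure, and because the nitromethane carbon ends up bonded to both alpha carbons, the site of first attack has no effect on the product.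

Step 5
Reactants: 11 2-(2,4-dibromophenoxy)-4-nitrophenol
Product: 12 2-(2,4-dibromophenoxy)-4-nitrophenyl methanesulfonate
Conditions: MsCl (1.2 equiv), Et3N (1.5 equiv), CH2Cl2, 0 °C
Reagents that add atoms: methanesulfonyl chloride, CS(=O)(=O)Cl
Why: O-sulfonylation of the acidic nitrophenol masks the phenol as an electron-poor, oxidation-resistant ester, so that the later para-aminophenol stage cannot be oxidized to a quinone imine by the brominating agent or the nitrite.

Step 6
Reactants: 12 2-(2,4-dibromophenoxy)-4-nitrophenyl methanesulfonate
Product: 13 4-amino-2-(2,4-dibromophenoxy)phenyl methanesulfonate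
Conditions: Fe powder (5 equiv), AcOH, EtOH, 70 °C
Reagents that add atoms: none
Why: Béchamp-type reduction of the nitro group by zerovalent iron in acetic acid proceeds by electron transfer that should leave the aryl bromides, the diaryl ether and the mesylate untouched, whereas catalytic hydrogenation would risk hydrodebromination.

Step 7
Reactants: 13 4-amino-2-(2,4-dibromophenoxy)phenyl methanesulfonate
Product: 14 4-amino-3,5-dibromo-2-(2,4-dibromophenoxy)phenyl methanesulfonate
Conditions: NBS (2.05 equiv), MeCN, 0 °C to rt
Reagents that add atoms: N-bromosuccinimide, O=C1CCC(=O)N1Br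
Why: Electrophilic aromatic bromination should be directed by the free amino group to its two ortho positions C3 and C5 (its para position C1 carries the mesylate), both reinforced by the ether oxygen at C2, while C6 next to the mesylate and the already dibrominated ring B are deactivated.

Step 8
Reactants: 14 4-amino-3,5-dibromo-2-(2,4-dibromophenoxy)phenyl methanesulfonate
Product: 16 3,5-dibromo-4-chloro-2-(2,4-dibromophenoxy)phenyl methanesulfonate, via arenediazonium chloride 15 (not isolated)
Conditions: tBuONO (1.5 equiv), CuCl2 (1.2 equiv), MeCN, 0 °C to 65 °C
Reagents that add atoms: copper dichloride CuCl2, Cl[Cu]Cl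
Why: Sandmeyer chlorodediazoniation under non-aqueous conditions, in which tert-butyl nitrite diazotizes the weakly basic, hindered 2,6-dibromoaniline in solution and CuCl2 transfers chlorine to the aryl radical formed on loss of dinitrogen, while the mesylate and the aryl bromides should survive.

Step 9
Reactants: 16 3,5-dibromo-4-chloro-2-(2,4-dibromophenoxy)phenyl methanesulfonate
Product: 17 3,5-dibromo-4-chloro-2-(2,4-dibromophenoxy)phenol
Conditions: NaOH (3 equiv), 1,4-dioxane/H2O, 70 °C; then 1 M HCl
Reagents that add atoms: none
Why: Saponification of the aryl sulfonate by hydroxide attack at sulfur releases the well-stabilized polyhalophenoxide, the alcohol-free medium avoids methyl transfer to the phenoxide, and the unactivated aryl halides and the diaryl ether are not open to SNAr under these conditions.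

## Compound list

1 | 2,4-dibromophenol | Oc1ccc(Br)cc1Br | starting material
2 | chloroacetone | CC(=O)CCl | starting material
3 | 1-(2,4-dibromophenoxy)propan-2-one | CC(=O)COc1ccc(Br)cc1Br | intermediate
4 | N,N-dimethylformamide dimethyl acetal | COC(OC)N(C)C | starting material
5 | (Z)-3-(2,4-dibromophenoxy)-4-(dimethylamino)but-3-en-2-one | CC(=O)/C(Oc1ccc(Br)cc1Br)=C/N(C)C | intermediate
6 | ethyl formate | CCOC=O | starting material
7 | (1Z,4Z)-4-(2,4-dibromophenoxy)-5-(dimethylamino)-1-hydroxypenta-1,4-dien-3-one (formed as its potassium enolate, not isolated) | O/C=C\C(=O)/C(Oc1ccc(Br)cc1Br)=C/N(C)C | intermediate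
8 | 3-(2,4-dibromophenoxy)-4H-pyran-4-one | O=c1ccocc1Oc1ccc(Br)cc1Br | intermediate
9 | nitromethane | C[N+](=O)[O-] | starting material
10 | (2Z,5E)-5-(2,4-dibromophenoxy)-6-hydroxy-1-nitrohexa-2,5-dien-4-one (formed as its enolate, not isolated) | O=[N+]([O-])C/C=C\C(=O)/C(Oc1ccc(Br)cc1Br)=C\O | intermediate
11 | 2-(2,4-dibromophenoxy)-4-nitrophenol | Oc1ccc([N+](=O)[O-])cc1Oc1ccc(Br)cc1Br | intermediate
12 | 2-(2,4-dibromophenoxy)-4-nitrophenyl methanesulfonate | CS(=O)(=O)Oc1ccc([N+](=O)[O-])cc1Oc1ccc(Br)cc1Br | intermediate
13 | 4-amino-2-(2,4-dibromophenoxy)phenyl methanesulfonate | CS(=O)(=O)Oc1ccc(N)cc1Oc1ccc(Br)cc1Br | intermediate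
14 | 4-amino-3,5-dibromo-2-(2,4-dibromophenoxy)phenyl methanesulfonate | CS(=O)(=O)Oc1cc(Br)c(N)c(Br)c1Oc1ccc(Br)cc1Br | intermediate
15 | 2,6-dibromo-3-(2,4-dibromophenoxy)-4-(methanesulfonyloxy)benzenediazonium chloride (not isolated) | CS(=O)(=O)Oc1cc(Br)c([N+]#N)c(Br)c1Oc1ccc(Br)cc1Br.[Cl-] | intermediate
16 | 3,5-dibromo-4-chloro-2-(2,4-dibromophenoxy)phenyl methanesulfonate | CS(=O)(=O)Oc1cc(Br)c(Cl)c(Br)c1Oc1ccc(Br)cc1Br | intermediate
17 | 3,5-dibromo-4-chloro-2-(2,4-dibromophenoxy)phenol | Oc1cc(Br)c(Cl)c(Br)c1Oc1ccc(Br)cc1Br | target

## Step count and risks

Total step count: 9. Longest linear sequence: 9 steps.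

Steps most likely to fail:

1. Step 4 (key step). The pyranone, unsubstituted at both alpha carbons, may be opened by alkoxide or nitronate without reclosing, or the open-chain dienone may oligomerize by intermolecular Michael addition before the intramolecular Henry closure takes place. The fallback sets out from 1 and comes back at 11 by building the diaryl ether on a preformed nitroarene. Chan–Lam–Evans O-arylation of 1 with (2-methoxy-5-nitrophenyl)boronic acid, COc1ccc([N+](=O)[O-])cc1B(O)O (Cu(OAc)2, pyridine, 4 Å sieves, CH2Cl2, air, rt), should give 2-(2,4-dibromophenoxy)-1-methoxy-4-nitrobenzene F1. This oxidative copper coupling at room temperature does not engage aryl bromides. Selective cleavage of the methyl ether with BBr3 (CH2Cl2, −78 °C to 0 °C), which leaves the diaryl ether intact, should then give 11.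

2. Step 3. Claisen formylation of the weakly acidic methyl group of the vinylogous amide may be slow or reverse, and the enaminone may be hydrolysed on acidification before the ring closes. The fallback sets out from 3 and comes back at 8 by bringing in both one-carbon units at the aminal oxidation level. Heating 3 with an excess of tert-butoxybis(dimethylamino)methane (toluene, 110 °C) should give the bis-enaminone (1Z,4E)-2-(2,4-dibromophenoxy)-1,5-bis(dimethylamino)penta-1,4-dien-3-one F2. Warming F2 in aqueous HCl/THF should hydrolyse one enamine terminus to the enol and close the ring to 8 with loss of dimethylamine.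

3. Step 8. The aryl radical flanked by two ortho bromines may abstract hydrogen from the medium faster than it accepts chlorine from copper (hydrodediazoniation), and chloride may displace an ortho bromine on the strongly activated diazonium ion. The fallback sets out from 14 and comes back at 16 through a carbon–boron intermediate made in the absence of chloride. Sandmeyer-type borylation of 14 (tBuONO, bis(pinacolato)diboron, MeCN, rt) should give 3,5-dibromo-2-(2,4-dibromophenoxy)-4-(4,4,5,5-tetramethyl-1,3,2-dioxaborolan-2-yl)phenyl methanesulfonate F3. Copper-mediated chlorodeboronation of F3 (CuCl2, MeOH/H2O, 80 °C) should then give 16.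

## Further compounds

F1 | step 4 | 2-(2,4-dibromophenoxy)-1-methoxy-4-nitrobenzene | COc1ccc([N+](=O)[O-])cc1Oc1ccc(Br)cc1Br
F2 | step 3 | (1Z,4E)-2-(2,4-dibromophenoxy)-1,5-bis(dimethylamino)penta-1,4-dien-3-one | CN(C)/C=C/C(=O)/C(Oc1ccc(Br)cc1Br)=C/N(C)C
F3 | step 8 | 3,5-dibromo-2-(2,4-dibromophenoxy)-4-(4,4,5,5-tetramethyl-1,3,2-dioxaborolan-2-yl)phenyl methanesulfonate | CS(=O)(=O)Oc1cc(Br)c(B2OC(C)(C)C(C)(C)O2)c(Br)c1Oc1ccc(Br)cc1Br
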